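Cuts, in retrosynthetic order: the eight O–benzyl bonds; the ester bond O7–C(=O) of the gallate; the two aryl–oxygen bonds O1–C8a (pyran ring) and C5–O5; C2–C1' (ring B); C4–C4a (ring A).
Forward order: rings A and B are bought. Ring A (3,5-dibromophenol, O7 as MOM ether) is joined through C4a to C4 of methyl (R)-glycidate, and ring B is added to C2 as a Grignard reagent. The pyran ring, the only ring made, closes last through O1–C8a; O7 is then freed and galloylated, and all benzyl groups are removed.
Enabling feature: ring A is 1,3,5-trioxygenated, and C5 and C8a are mirror-related across the axis C4a···C7. An open precursor with C–Br at both carbons therefore needs no site selection, the surviving C5–Br takes up the O5 benzyl ether in the same flask, and O7, which lies on the axis, is unique from step 1.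
Stereochemistry: C3 comes from the glycidate, and C2 from a chelation-controlled 1,2-syn aryl addition. The closure makes the aryl–O bond and leaves C2–O intact, so syn-(1R,2R) maps with retention onto 2,3-cis-(2R,3R).
Helper: the O3 benzyl ether is the chelating group in step 7, blocks five-membered closure through O3 in step 8, and leaves with the other benzyl groups in step 11.

Key step: step 8

Assumption: compounds 1, 3, 9 and 17 are taken as catalogue compounds, and flavan numbering (O1, C2, C3, C4, C4a, C5–C8, C8a, primed atoms for ring B) is used for the open-chain intermediates as well.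

Step 1
Reactants: 1 3,5-dibromophenol
Product: 2 1,3-dibromo-5-(methoxymethoxy)benzene
Conditions: NaH, MOMCl, DMF, 0 °C to rt
Reagents that add atoms: chloromethyl methyl ether (MOMCl), SMILES COCCl
Why: Williamson-type O-alkylation of the sodium phenoxide should give an acetal on O7 that withstands amide bases, organometallics, hydride and hot carbonate, yet can be cleaved later by mild acid beside benzyl ethers.

Step 2
Reactants: 2 1,3-dibromo-5-(methoxymethoxy)benzene; 3 methyl (R)-glycidate
Product: 6 methyl (R)-3-[2,6-dibromo-4-(methoxymethoxy)phenyl]-2-hydroxypropanoate, via aryllithium 4 (not isolated), via arylmagnesium bromide 5 (not isolated)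
Conditions: LiN(i-Pr)2 (1.05 equiv), THF, −78 °C; MgBr2·OEt2, −78 to −40 °C; CuBr·SMe2 (20 mol %), then 3, −40 to −20 °C; aq. NH4Cl
Reagents that add atoms: none
Why: Deprotonative lithiation should take the most acidic ring proton, the one flanked by both bromines (future C4a), and after lithium-to-magnesium exchange the copper-catalysed Grignard opening of the glycidic ester occurs by SN2 attack at the unsubstituted epoxide carbon, so the C3–O bond and its (R) configuration are not touched.

Step 3
Reactants: 6 methyl (R)-3-[2,6-dibromo-4-(methoxymethoxy)phenyl]-2-hydroxypropanoate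
Product: 7 methyl (R)-2-(benzyloxy)-3-[2,6-dibromo-4-(methoxymethoxy)phenyl]propanoate
Conditions: BnBr, Ag2O, CH2Cl2, rt, dark
Reagents that add atoms: benzyl bromide, SMILES BrCc1ccccc1
Why: Silver-oxide-mediated Williamson etherification works without a free alkoxide or enolate, so the stereocentre next to the ester should not epimerise.

Step 4
Reactants: 7 methyl (R)-2-(benzyloxy)-3-[2,6-dibromo-4-(methoxymethoxy)phenyl]propanoate
Product: 8 (R)-2-(benzyloxy)-3-[2,6-dibromo-4-(methoxymethoxy)phenyl]propanal
Conditions: i-Bu2AlH (1.1 equiv), CH2Cl2, −78 °C; aqueous work-up; used crude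
Reagents that add atoms: none
Why: Partial hydride reduction of an α-alkoxy ester stops at −78 °C at the chelated aluminium hemiacetal, which releases the aldehyde only on work-up, and the aryl bromides, MOM acetal and benzyl ether are inert to it.

Step 5
Reactants: 9 5-bromo-1,2,3-trimethoxybenzene
Product: 10 5-bromobenzene-1,2,3-triol
Conditions: BBr3, CH2Cl2, −78 °C to rt; H2O
Reagents that add atoms: none
Why: Lewis-acid ether cleavage with BBr3 removes aryl methyl ethers through bromide attack on the boron-activated O–CH3 groups and leaves the aryl bromide alone.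

Step 6
Reactants: 10 5-bromobenzene-1,2,3-triol
Product: 11 1,2,3-tris(benzyloxy)-5-bromobenzene
Conditions: BnBr, K2CO3, DMF, 60 °C, argon
Reagents that add atoms: benzyl bromide, SMILES BrCc1ccccc1
Why: Threefold Williamson etherification under exclusion of air, because the triol is oxidation-prone in base, installs on ring B the same hydrogenolysable group used everywhere else.

Step 7
Reactants: 11 1,2,3-tris(benzyloxy)-5-bromobenzene; 8 (R)-2-(benzyloxy)-3-[2,6-dibromo-4-(methoxymethoxy)phenyl]propanal
Product: 13 (1R,2R)-2-(benzyloxy)-3-[2,6-dibromo-4-(methoxymethoxy)phenyl]-1-[3,4,5-tris(benzyloxy)phenyl]propan-1-ol, via aryl Grignard reagent 12 (not isolated)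
Conditions: Mg, THF, 45 °C; then 8, MgBr2·OEt2, CH2Cl2, −78 °C; aq. NH4Cl
Reagents that add atoms: none
Why: In this Grignard addition under Cram-chelate control, magnesium ties the aldehyde oxygen and the O3 benzyl ether into a five-membered chelate and the aryl group attacks the face opposite the CH2–ring A substituent, which should set C2 as (R) in the 1,2-syn relation to C3; at −78 °C the ring A bromides do not exchange with the Grignard reagent.

Step 8
Reactants: 13 (1R,2R)-2-(benzyloxy)-3-[2,6-dibromo-4-(methoxymethoxy)phenyl]-1-[3,4,5-tris(benzyloxy)phenyl]propan-1-ol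
Product: 15 (2R,3R)-3,5-bis(benzyloxy)-7-(methoxymethoxy)-2-[3,4,5-tris(benzyloxy)phenyl]chromane, via 5-bromochroman 14 (not isolated)
Conditions: [(C3H5)PdCl]2 (2.5 mol %), RockPhos (6 mol %), Cs2CO3 (3.5 equiv), 4 Å molecular sieves, toluene, 80 °C; then BnOH (2 equiv), 100 °C
Reagents that add atoms: benzyl alcohol, SMILES OCc1ccccc1
Why: Zerovalent palladium inserts into one C–Br bond of ring A, the carbonate base exchanges bromide on divalent palladium for the C2 alkoxide to give a seven-membered oxapalladacycle, and C–O reductive elimination forms O1–C8a; a second catalytic cycle on the remaining C5–Br with benzyl alcohol then completes the 1,3,5-trioxygenation of ring A. The closest known reaction types are the intramolecular Buchwald–Hartwig-type etherification of aryl bromides with secondary alcohols (chroman synthesis) and its intermolecular version with primary alcohols, both served by the same bulky biarylphosphine. The pyran ring closes as a six-membered ring by reductive elimination from the seven-membered palladacycle, C4a and C8a of ring A being two of its members. No stereocentre is made: the bonds C2–O1 and C3–O3 are never broken, so the syn-(1R,2R) array of 13 is carried with retention into the 2,3-cis-(2R,3R) chroman. Site selectivity is not required, because the two C–Br bonds are exchanged by rotation about C4–C4a and closure at either gives 14 (even benzyloxylation before closure would converge on 15), and O1 is the only free hydroxyl, the O3 benzyl ether ruling out five-membered closure to a dihydrobenzofuran. The selectivity that is needed, reductive elimination over β-hydride elimination of the secondary benzylic alkoxide, is secured by the hindered electron-rich ligand and by the intramolecular setting.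

Step 9
Reactants: 15 (2R,3R)-3,5-bis(benzyloxy)-7-(methoxymethoxy)-2-[3,4,5-tris(benzyloxy)phenyl]chromane
Product: 16 (2R,3R)-3,5-bis(benzyloxy)-2-[3,4,5-tris(benzyloxy)phenyl]chroman-7-ol
Conditions: HCl (cat.), MeOH–THF, 40 °C
Reagents that add atoms: none
Why: Acid-catalysed transacetalisation to methanol cleaves the aryl MOM acetal far faster than benzyl ethers or the C2–O1 bond, the methanol traps the formaldehyde unit away from the nucleophilic ring A, and O7 emerges as the only free hydroxyl of the molecule.

Step 10
Reactants: 16 (2R,3R)-3,5-bis(benzyloxy)-2-[3,4,5-tris(benzyloxy)phenyl]chroman-7-ol; 17 3,4,5-tris(benzyloxy)benzoic acid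
Product: 18 (2R,3R)-3,5-bis(benzyloxy)-2-[3,4,5-tris(benzyloxy)phenyl]chroman-7-yl 3,4,5-tris(benzyloxy)benzoate
Conditions: EDC·HCl, DMAP, CH2Cl2, rt
Reagents that add atoms: none
Why: Steglich-type esterification through the acylpyridinium ion acylates the unhindered O7 phenol, and regiochemistry is not an issue because O3, O5 and all ring B oxygens are benzylated.

Step 11
Reactants: 18 (2R,3R)-3,5-bis(benzyloxy)-2-[3,4,5-tris(benzyloxy)phenyl]chroman-7-yl 3,4,5-tris(benzyloxy)benzoate
Product: 19 (−)-epigallocatechin 7-O-gallate, (2R,3R)-3,5-dihydroxy-2-(3,4,5-trihydroxyphenyl)chroman-7-yl 3,4,5-trihydroxybenzoate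
Conditions: H2 (1 atm), Pd(OH)2/C, THF–MeOH, rt
Reagents that add atoms: none
Why: Catalytic hydrogenolysis removes all eight benzyl ethers under neutral conditions, which should spare the aryl ester, avoid base-induced epimerisation at C2 of the free polyphenol, and leave the cyclic C2–O1 bond in place.

Compound list
1 | 3,5-dibromophenol | Oc1cc(Br)cc(Br)c1 | starting material
2 | 1,3-dibromo-5-(methoxymethoxy)benzene | COCOc1cc(Br)cc(Br)c1 | intermediate
3 | methyl (R)-glycidate (methyl (2R)-oxirane-2-carboxylate) | COC(=O)[C@H]1CO1 | starting material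
4 | 2,6-dibromo-4-(methoxymethoxy)phenyllithium | [Li]c1c(Br)cc(OCOC)cc1Br | intermediate
5 | 2,6-dibromo-4-(methoxymethoxy)phenylmagnesium bromide | Br[Mg]c1c(Br)cc(OCOC)cc1Br | intermediate
6 | methyl (R)-3-[2,6-dibromo-4-(methoxymethoxy)phenyl]-2-hydroxypropanoate | COC(=O)[C@H](O)Cc1c(Br)cc(OCOC)cc1Br | intermediate
7 | methyl (R)-2-(benzyloxy)-3-[2,6-dibromo-4-(methoxymethoxy)phenyl]propanoate | COC(=O)[C@H](OCc1ccccc1)Cc1c(Br)cc(OCOC)cc1Br | intermediate
8 | (R)-2-(benzyloxy)-3-[2,6-dibromo-4-(methoxymethoxy)phenyl]propanal | O=C[C@H](OCc1ccccc1)Cc1c(Br)cc(OCOC)cc1Br | intermediate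
9 | 5-bromo-1,2,3-trimethoxybenzene | COc1cc(Br)cc(OC)c1OC | starting material
10 | 5-bromobenzene-1,2,3-triol | Oc1cc(Br)cc(O)c1O | intermediate
11 | 1,2,3-tris(benzyloxy)-5-bromobenzene | Brc1cc(OCc2ccccc2)c(OCc2ccccc2)c(OCc2ccccc2)c1 | intermediate
12 | 3,4,5-tris(benzyloxy)phenylmagnesium bromide | Br[Mg]c1cc(OCc2ccccc2)c(OCc2ccccc2)c(OCc2ccccc2)c1 | intermediate
13 | (1R,2R)-2-(benzyloxy)-3-[2,6-dibromo-4-(methoxymethoxy)phenyl]-1-[3,4,5-tris(benzyloxy)phenyl]propan-1-ol | O[C@H](c1cc(OCc2ccccc2)c(OCc2ccccc2)c(OCc2ccccc2)c1)[C@H](OCc1ccccc1)Cc1c(Br)cc(OCOC)cc1Br | intermediate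
14 | (2R,3R)-3-(benzyloxy)-5-bromo-7-(methoxymethoxy)-2-[3,4,5-tris(benzyloxy)phenyl]chromane | COCOc1cc(Br)c2c(c1)O[C@H](c1cc(OCc3ccccc3)c(OCc3ccccc3)c(OCc3ccccc3)c1)[C@H](OCc1ccccc1)C2 | intermediate
15 | (2R,3R)-3,5-bis(benzyloxy)-7-(methoxymethoxy)-2-[3,4,5-tris(benzyloxy)phenyl]chromane | COCOc1cc(OCc3ccccc3)c2c(c1)O[C@H](c1cc(OCc3ccccc3)c(OCc3ccccc3)c(OCc3ccccc3)c1)[C@H](OCc1ccccc1)C2 | intermediate
16 | (2R,3R)-3,5-bis(benzyloxy)-2-[3,4,5-tris(benzyloxy)phenyl]chroman-7-ol | Oc1cc(OCc3ccccc3)c2c(c1)O[C@H](c1cc(OCc3ccccc3)c(OCc3ccccc3)c(OCc3ccccc3)c1)[C@H](OCc1ccccc1)C2 | intermediate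
17 | 3,4,5-tris(benzyloxy)benzoic acid | OC(=O)c1cc(OCc2ccccc2)c(OCc2ccccc2)c(OCc2ccccc2)c1 | starting material
18 | (2R,3R)-3,5-bis(benzyloxy)-2-[3,4,5-tris(benzyloxy)phenyl]chroman-7-yl 3,4,5-tris(benzyloxy)benzoate | O=C(Oc1cc(OCc3ccccc3)c2c(c1)O[C@H](c1cc(OCc3ccccc3)c(OCc3ccccc3)c(OCc3ccccc3)c1)[C@H](OCc1ccccc1)C2)c1cc(OCc2ccccc2)c(OCc2ccccc2)c(OCc2ccccc2)c1 | intermediate
19 | (−)-epigallocatechin 7-O-gallate | O=C(Oc1cc(O)c2c(c1)O[C@H](c1cc(O)c(O)c(O)c1)[C@H](O)C2)c1cc(O)c(O)c(O)c1 | target

Total step count: 11. Longest linear sequence: 9 (steps 1–4 and 7–11).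

Steps most likely to fail

Step 8. The divalent palladium alkoxide of the secondary benzylic alcohol may undergo β-hydride elimination, which oxidises C2 and hydrodebrominates ring A. The second, intermolecular coupling at the hindered C5–Br may also stall. The fallback sets out from 13 and comes back at 15. It changes the metal and uncouples the two C–O bond formations. The ring is closed by an Ullmann-type etherification (CuI, 1,10-phenanthroline, Cs2CO3, toluene, 110 °C), for which β-hydride loss is not a ready pathway, and 14 is isolated. A copper-catalysed hydroxylation of the C5–Br bond (CuI, oxalamide ligand, LiOH, DMSO–H2O, 80 °C) then gives the phenol (2R,3R)-3-(benzyloxy)-7-(methoxymethoxy)-2-[3,4,5-tris(benzyloxy)phenyl]chroman-5-ol F1. Treatment of this phenol with BnBr and K2CO3 in DMF gives 15.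

Step 2. The hindered, bromine-stabilised aryl-metal may open the epoxide too slowly. Attack at the ester, opening of the epoxide by bromide, or loss of metal bromide to an aryne on warming could then take over. The fallback sets out from 2 and comes back at 8. It uses an ester-free epoxide under Lewis-acid activation at a temperature where 4 is stable, and adjusts the oxidation level afterwards. Aryllithium 4 is treated at −78 °C with BF3·OEt2 and tert-butyl[(2R)-oxiran-2-ylmethoxy]diphenylsilane to give (R)-1-(tert-butyldiphenylsilyloxy)-3-[2,6-dibromo-4-(methoxymethoxy)phenyl]propan-2-ol F2. NaH and BnBr give its benzyl ether, (R)-[2-(benzyloxy)-3-[2,6-dibromo-4-(methoxymethoxy)phenyl]propoxy](tert-butyl)diphenylsilane F3. Desilylation with n-Bu4NF gives (R)-2-(benzyloxy)-3-[2,6-dibromo-4-(methoxymethoxy)phenyl]propan-1-ol F4, and Dess–Martin oxidation gives 8.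

Step 7. Facial selectivity may be poor if THF from the Grignard solution competes with O3 for magnesium and the chelate is not formed. The fallback sets out from 8 (with 12) and comes back at 13. It sets C2 by reduction instead of by addition. The addition is run without regard to selectivity, giving 13 together with its epimer (1S,2R)-2-(benzyloxy)-3-[2,6-dibromo-4-(methoxymethoxy)phenyl]-1-[3,4,5-tris(benzyloxy)phenyl]propan-1-ol F5. The mixture is oxidised with Dess–Martin periodinane to (R)-2-(benzyloxy)-3-[2,6-dibromo-4-(methoxymethoxy)phenyl]-1-[3,4,5-tris(benzyloxy)phenyl]propan-1-one F6. This ketone is reduced with LiBH(s-Bu)3 in THF at −78 °C under Felkin–Anh control, with hydride arriving anti to the benzyloxy group, which should return the syn alcohol 13.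

Further compounds
F1 | step 8 | (2R,3R)-3-(benzyloxy)-7-(methoxymethoxy)-2-[3,4,5-tris(benzyloxy)phenyl]chroman-5-ol | COCOc1cc(O)c2c(c1)O[C@H](c1cc(OCc3ccccc3)c(OCc3ccccc3)c(OCc3ccccc3)c1)[C@H](OCc1ccccc1)C2
F2 | step 2 | (R)-1-(tert-butyldiphenylsilyloxy)-3-[2,6-dibromo-4-(methoxymethoxy)phenyl]propan-2-ol | CC(C)(C)[Si](c1ccccc1)(c1ccccc1)OC[C@H](O)Cc1c(Br)cc(OCOC)cc1Br
F3 | step 2 | (R)-[2-(benzyloxy)-3-[2,6-dibromo-4-(methoxymethoxy)phenyl]propoxy](tert-butyl)diphenylsilane | CC(C)(C)[Si](c1ccccc1)(c1ccccc1)OC[C@H](OCc1ccccc1)Cc1c(Br)cc(OCOC)cc1Br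
F4 | step 2 | (R)-2-(benzyloxy)-3-[2,6-dibromo-4-(methoxymethoxy)phenyl]propan-1-ol | OC[C@H](OCc1ccccc1)Cc1c(Br)cc(OCOC)cc1Br
F5 | step 7 | (1S,2R)-2-(benzyloxy)-3-[2,6-dibromo-4-(methoxymethoxy)phenyl]-1-[3,4,5-tris(benzyloxy)phenyl]propan-1-ol | O[C@@H](c1cc(OCc2ccccc2)c(OCc2ccccc2)c(OCc2ccccc2)c1)[C@H](OCc1ccccc1)Cc1c(Br)cc(OCOC)cc1Br
F6 | step 7 | (R)-2-(benzyloxy)-3-[2,6-dibromo-4-(methoxymethoxy)phenyl]-1-[3,4,5-tris(benzyloxy)phenyl]propan-1-one | O=C(c1cc(OCc2ccccc2)c(OCc2ccccc2)c(OCc2ccccc2)c1)[C@H](OCc1ccccc1)Cc1c(Br)cc(OCOC)cc1Br
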